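(The earlier runs and the new flask are simulated from invented constants, and the scatter is random.)

The question for the meeting was how much substrate the flask holds at 80 s, 4.0 min and 12 min.

* amount of substrate in percent of the substrate charged, at 80 s, 4.0 min and 12 min

| setting | Monday's | Sunday's | Tuesday's | flask |
|---|---|---|---|---|
| substrate | 0.020 M | 0.020 M | 0.010 M | 0.020 M |
| reagent in the second phase | 0.74 equiv | 1.7 equiv | 1.1 equiv | 1.10 equiv |
| remark | run made earlier | run made earlier | run made earlier |  |
| time |  |  |  | 12 min |
| volume of the second phase over the first |  |  |  | 0.50 |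

| run | time / min | substrate / % | product / % |
|---|---|---|---|
| Monday's | 0.500 | 97.7 | 1.6 |
| Monday's | 0.833 | 97.3 | 2.2 |
| Monday's | 1.33 | 93.1 | 5.4 |
| Monday's | 2.00 | 89.5 | 9.4 |
| Monday's | 3.00 | 83.6 | 16.2 |
| Monday's | 5.00 | 76.8 | 26.5 |
| Monday's | 8.00 | 67.9 | 32.7 |
| Sunday's | 0.500 | 95.2 | 3.5 |
| Sunday's | 0.833 | 94.2 | 7.9 |
| Sunday's | 1.33 | 85.5 | 16.9 |
| Sunday's | 2.00 | 77.0 | 23.3 |
| Sunday's | 3.00 | 66.0 | 35.4 |
| Sunday's | 5.00 | 48.2 | 50.9 |
| Sunday's | 8.00 | 33.6 | 66.5 |
| Tuesday's | 1.33 | 94.0 | 5.7 |
| Tuesday's | 3.00 | 86.1 | 13.0 |
| Tuesday's | 4.00 | 83.0 | 19.0 |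
| Tuesday's | 6.00 | 74.6 | 26.0 |
| Tuesday's | 8.00 | 67.9 | 32.7 |

(scatter of a reading: 1 percentage point)

- in the second phase: reagent in the second phase; everything else is in the first
- charges count per volume of the first phase; a concentration in a rate is the amount of a species over the volume of its own phase; every rate counts per litre of the first phase
- the earlier runs hold the two phases in the same ratio of volumes as the flask asked about
- a reading or a percentage of product counts all its forms, free or not

The first speaker reported that Sunday's last reading gives 9.41 min for the equal-charge time τ. τ is the time at which a one-to-one bimolecular reaction with equal charges would leave 0.5 of the substrate. It is read from the fraction s of substrate left at time t, with q equivalents of reagent in the second phase, as τ = (q − 1)t / ln[(q − 1 + s)/(qs)]. She added that Tuesday's last reading gives 19.0 min, which becomes 9.51 min when scaled to the flask's substrate charge, close to Sunday's value.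

The second speaker objected that τ does not stay put. Sunday's reading at 1.33 min gives 13.8 min, longer than the same run's last value, which he read as a lag, an induction period.

The third speaker pointed to Monday's last reading, with reagent in the second phase at 0.74 equiv: it gives 11.5 min, longer than Sunday's. So the late value is not one number either, and these values are readings with their scatter.

The meeting agreed to use the early τ for the early time and the mean of the two late values, 10.4 min, for the later times. With s = (q − 1)/(q·exp[(q − 1)t/τ] − 1), the flask comes to 90.3 %, 69.9 % and 42.7 %.

The forecast, read against “a simple bimolecular model”, gives 88 %, 70 % and 42 %, lower than the meeting's figure at 80 s.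

The flask gives 90.2 %, 69.3 % and 44.0 %.

    reagent in the reaction phase ⇌ reagent in the second phase, rate k1*([reagent in the reaction phase] - [reagent in the second phase]/K1) per volume of the first phase (partition coefficient = 2.60, kL = 0.0140 s⁻¹)
    substrate + reagent in the reaction phase → product (k = 0.280 M⁻¹ s⁻¹)
    reagent in the reaction phase → decomposed reagent (k = 0.00180 s⁻¹)
    crystals ⇌ product, rate k4*(cs4 - [product]) while solid is left; crystals form when [product] > cs4 (solubility = 14.0 mM, k = 0.170 s⁻¹)

At 1.46 min the flask makes reagent in the reaction phase 1.08 times as fast as it uses it up, each step taken net. Read from the flask's own amounts, τ goes from 13.6 min at 80 s to 10.1 min at 4.0 min and 11.0 min at 12 min. Monday's run, read the same way, goes from 10.9 min at 3.00 min to 11.5 min at 8.00 min.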